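**Plan**

1. Retrosynthetic cuts, in order: C4–C4a (ring C, the last C–C bond), the five O–Si bonds, O1–C2 (aryl propargyl ether), C6–C1'' (Heck) and C2–C3 (acetylide plus aldehyde).
2. Forward: rings A and B are bought as arenes. Ring A is made into a phenol that already carries the side chain, ring B into a racemic propargylic acetate. The two are joined at O1–C2, the alkyne terminus is raised to a siloxyalkyne, and ring C is closed last, before global desilylation.
3. Enabling feature: in the open precursor ring A is a 4-alkenyl-3,5-bis(silyloxy)phenyl ether with a mirror plane through C6 and C8a. C4a and C8 are one and the same position, each ortho to O1 and ortho/para to the other two oxygens, so ring C can only close to the 6-alkenyl-5,7-dioxygenated chromane.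
4. The siloxyalkyne holds C4 at the ketone oxidation level while C3 is sp-hybridised. No β-aryloxy carbonyl compound, the species that loses the phenol by elimination, exists before ring closure; afterwards the ketone stays masked as a silyl enol ether until the last step.
5. Stereochemistry: C3'' comes from (S)-β-citronellene and is never touched; C2 is set by an enantioconvergent copper-catalysed propargylic etherification of the racemic acetate; the E-alkene is set by the Heck reaction.

Key step: step 8

Assumption: the (R,R)-Ph-pybox copper catalyst is taken to deliver the (S)-ether 12; if the facial preference is the reverse, the (S,S)-ligand is used instead.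

Abbreviations: TBS = tert-butyldimethylsilyl, TIPS = triisopropylsilyl. Locants follow flavanone numbering (O1, C2–C4, C4a, C5–C8, C8a; side chain C1''–C8'').

**Route**

Step 1
Reactants: 1 2-iodoresorcinol (2-iodobenzene-1,3-diol)
Product: 2 2-iodo-1,3-bis(tert-butyldimethylsilyloxy)benzene
Conditions: TBSCl, imidazole, DMF, rt
Reagents that add atoms: tert-butyldimethylsilyl chloride, CC(C)(C)[Si](C)(C)Cl
Why: Imidazole-mediated silylation of both phenols (standard silyl ether formation); no selectivity is needed.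

Step 2
Reactants: 2 2-iodo-1,3-bis(tert-butyldimethylsilyloxy)benzene
Product: 4 4-iodo-3,5-bis(tert-butyldimethylsilyloxy)phenol, via pinacol arylboronate 3 (not isolated)
Conditions: [Ir(OMe)(cod)]2 (1.5 mol%), 4,4'-di-tert-butyl-2,2'-bipyridine (3 mol%), B2pin2 (0.55 equiv), THF, 60 °C; then Oxone, acetone/H2O, rt
Reagents that add atoms: bis(pinacolato)diboron, CC1(C)OB(OC1(C)C)B1OC(C)(C)C(C)(C)O1 (boronate group of 3 only); Oxone (potassium peroxymonosulfate), [K+].[O-]S(=O)(=O)OO (the phenol oxygen)
Why: Iridium-catalysed aromatic C–H borylation is governed by sterics and should occur only at the single C–H with no ortho substituent (aryl iodides are tolerated), and ipso-oxidation of the boronate by peroxymonosulfate then gives the phenol para to iodine in the same flask (C–H borylation–oxidation).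

Step 3
Reactants: 4 4-iodo-3,5-bis(tert-butyldimethylsilyloxy)phenol; 5 (S)-β-citronellene [(3S)-3,7-dimethylocta-1,6-diene]
Product: 6 4-[(1E,3S)-3,7-dimethylocta-1,6-dien-1-yl]-3,5-bis(tert-butyldimethylsilyloxy)phenol
Conditions: Pd[P(t-Bu)3]2 (3 mol%), Cy2NMe, toluene, 80 °C
Reagents that add atoms: none
Why: Mizoroki–Heck reaction: the arylpalladium adds to the unsubstituted alkene carbon of 5 and syn β-hydride elimination towards the benzylic hydrogen gives the conjugated E-styrene, the trisubstituted alkene and the chiral-pool stereocentre C3'' being left untouched, while the silyl groups can turn towards the unsubstituted ring positions and keep the C–I site accessible.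

Step 4
Reactants: 7 3,4-dihydroxybenzaldehyde
Product: 8 3,4-bis(tert-butyldimethylsilyloxy)benzaldehyde
Conditions: TBSCl, imidazole, DMF, rt
Reagents that add atoms: tert-butyldimethylsilyl chloride, CC(C)(C)[Si](C)(C)Cl
Why: Standard bis-silylation of the catechol, which gives ring B the same fluoride-labile protection as ring A.

Step 5
Reactants: 8 3,4-bis(tert-butyldimethylsilyloxy)benzaldehyde; 9 ethynylmagnesium bromide
Product: 11 rac-1-[3,4-bis(tert-butyldimethylsilyloxy)phenyl]prop-2-yn-1-yl acetate, via bromomagnesium alkoxide 10 (not isolated)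
Conditions: HC≡CMgBr, THF, 0 °C; then Ac2O, 0 °C to rt
Reagents that add atoms: acetic anhydride, CC(=O)OC(C)=O
Why: Grignard 1,2-addition of the acetylide to the aldehyde and O-acetylation of the magnesium alkoxide in the same flask; the new carbinol centre is deliberately racemic because step 6 is enantioconvergent.

Step 6
Reactants: 6 4-[(1E,3S)-3,7-dimethylocta-1,6-dien-1-yl]-3,5-bis(tert-butyldimethylsilyloxy)phenol; 11 rac-1-[3,4-bis(tert-butyldimethylsilyloxy)phenyl]prop-2-yn-1-yl acetate
Product: 12 5-{[(1S)-1-[3,4-bis(tert-butyldimethylsilyloxy)phenyl]prop-2-yn-1-yl]oxy}-2-[(1E,3S)-3,7-dimethylocta-1,6-dien-1-yl]-1,3-bis(tert-butyldimethylsilyloxy)benzene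
Conditions: Cu(OTf)·0.5C6H6 (5 mol%), (R,R)-Ph-pybox (10 mol%), i-Pr2NEt, ClCH2CH2Cl, 0 °C
Reagents that add atoms: none
Why: Copper-catalysed enantioselective propargylic etherification: both enantiomers of 11 ionise through the copper acetylide to the same planar copper allenylidene, and the pybox ligand directs the phenoxide oxygen of 6 to one face of the γ-carbon, which sets C2 as (S) from the racemate, the ortho carbons of 6 being shielded from C-alkylation by the adjacent silyloxy groups.

Step 7
Reactants: 12 the (S)-aryl propargyl ether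
Product: 15 5-{[(1R)-1-[3,4-bis(tert-butyldimethylsilyloxy)phenyl]-3-(triisopropylsilyloxy)prop-2-yn-1-yl]oxy}-2-[(1E,3S)-3,7-dimethylocta-1,6-dien-1-yl]-1,3-bis(tert-butyldimethylsilyloxy)benzene (same spatial arrangement at the carbinol carbon as in 12; the descriptor changes only because the siloxyalkynyl group now outranks the aryl group), via lithium acetylide 13 (not isolated), via lithium ynolate 14 (not isolated)
Conditions: n-BuLi, THF, −78 °C; t-BuOOLi (from t-BuOOH and LiN(SiMe3)2), −78 to 0 °C; i-Pr3SiOTf, −78 to 0 °C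
Reagents that add atoms: tert-butyl hydroperoxide, CC(C)(C)OO (the alkynyl oxygen); triisopropylsilyl triflate, CC(C)[Si](OS(=O)(=O)C(F)(F)F)(C(C)C)C(C)C; n-butyllithium, [Li]CCCC (lithium of 13 and 14 only)
Why: Electrophilic oxygenation of the lithium acetylide by lithium tert-butyl peroxide gives the ynolate, which the bulky silyl triflate traps on oxygen (acetylide oxidation–O-silylation); no bond to C2 is made or broken, so its configuration is kept.

Step 8
Reactants: 15 the triisopropylsilyl ynol ether
Product: 16 (2S)-2-[3,4-bis(tert-butyldimethylsilyloxy)phenyl]-5,7-bis(tert-butyldimethylsilyloxy)-6-[(1E,3S)-3,7-dimethylocta-1,6-dien-1-yl]-4-(triisopropylsilyloxy)-2H-chromene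
Conditions: HNTf2 (5–10 mol%), CH2Cl2, −78 to −40 °C; then Et3N
Reagents that add atoms: none
Why: Protonation of the siloxyalkyne at C3 gives a silyl ketenium ion whose C4 is attacked by the ring A carbon ortho to O1, and loss of the ring proton returns the acid and leaves the C3=C4 silyl enol ether; the closest known reaction type is the Brønsted acid-promoted carbocyclisation of arene-tethered siloxyalkynes to tetralone enol ethers, a relative of Friedel–Crafts acylation. Ring C closes in the 6-endo-dig mode, both alkyne carbons ending in the ring. No stereocentre is created: C2 is carried through because neither its C–H nor its C–O bond takes part, and the product, which has no C3 methylene next to a C4 carbonyl, cannot open to a chalcone. The selectivity needed is regiochemical (alkenyl group at C6 and not C8, attack by ring A and not ring B); it is secured by the mirror plane of the 4-alkenyl-3,5-bis(silyloxy)phenoxy ring, which makes the two ortho carbons identical and triply oxygen-activated, whereas ring B could only attack through a 5-endo closure from a less activated carbon. The ynol ether is the most basic site, so catalytic acid at low temperature should spare the side-chain alkenes and the aryl silyl ethers, and quenching with Et3N before warming guards C2 against ionisation of the O1–C2 bond.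

Step 9
Reactants: 16 the 4-silyloxy-2H-chromene
Product: 17 (2S)-2-(3,4-dihydroxyphenyl)-6-[(1E,3S)-3,7-dimethylocta-1,6-dien-1-yl]-5,7-dihydroxychroman-4-one (target)
Conditions: Et3N·3HF, THF, 0 °C to rt
Reagents that add atoms: none
Why: Fluoride-mediated cleavage of all five Si–O bonds (global desilylation), after which the enol tautomerises to the C4 ketone by protonation at C3 in the weakly acidic medium; this avoids a persistent enolate, which would open the flavanone to a chalcone and racemise C2, and avoids strong acid that could cyclise the side chain.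

**Compound list**

1 | 2-iodoresorcinol | Oc1cccc(O)c1I | starting material
2 | 2-iodo-1,3-bis(tert-butyldimethylsilyloxy)benzene | CC(C)(C)[Si](C)(C)Oc1cccc(O[Si](C)(C)C(C)(C)C)c1I | intermediate
3 | 2-[4-iodo-3,5-bis(tert-butyldimethylsilyloxy)phenyl]-4,4,5,5-tetramethyl-1,3,2-dioxaborolane | CC(C)(C)[Si](C)(C)Oc1cc(B2OC(C)(C)C(C)(C)O2)cc(O[Si](C)(C)C(C)(C)C)c1I | intermediate
4 | 4-iodo-3,5-bis(tert-butyldimethylsilyloxy)phenol | CC(C)(C)[Si](C)(C)Oc1cc(O)cc(O[Si](C)(C)C(C)(C)C)c1I | intermediate
5 | (S)-β-citronellene, (3S)-3,7-dimethylocta-1,6-diene | CC(C)=CCC[C@H](C)C=C | starting material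
6 | 4-[(1E,3S)-3,7-dimethylocta-1,6-dien-1-yl]-3,5-bis(tert-butyldimethylsilyloxy)phenol | CC(C)=CCC[C@H](C)/C=C/c1c(O[Si](C)(C)C(C)(C)C)cc(O)cc1O[Si](C)(C)C(C)(C)C | intermediate
7 | 3,4-dihydroxybenzaldehyde | O=Cc1ccc(O)c(O)c1 | starting material
8 | 3,4-bis(tert-butyldimethylsilyloxy)benzaldehyde | O=Cc1ccc(O[Si](C)(C)C(C)(C)C)c(O[Si](C)(C)C(C)(C)C)c1 | intermediate
9 | ethynylmagnesium bromide | C#C[Mg]Br | starting material
10 | bromomagnesium 1-[3,4-bis(tert-butyldimethylsilyloxy)phenyl]prop-2-yn-1-olate (racemic) | C#CC(O[Mg]Br)c1ccc(O[Si](C)(C)C(C)(C)C)c(O[Si](C)(C)C(C)(C)C)c1 | intermediate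
11 | rac-1-[3,4-bis(tert-butyldimethylsilyloxy)phenyl]prop-2-yn-1-yl acetate | C#CC(OC(C)=O)c1ccc(O[Si](C)(C)C(C)(C)C)c(O[Si](C)(C)C(C)(C)C)c1 | intermediate
12 | (S)-aryl propargyl ether (name as in step 6) | C#C[C@@H](c1ccc(O[Si](C)(C)C(C)(C)C)c(O[Si](C)(C)C(C)(C)C)c1)Oc1cc(O[Si](C)(C)C(C)(C)C)c(/C=C/[C@@H](C)CCC=C(C)C)c(O[Si](C)(C)C(C)(C)C)c1 | intermediate
13 | lithium acetylide of 12 | [Li]C#C[C@@H](c1ccc(O[Si](C)(C)C(C)(C)C)c(O[Si](C)(C)C(C)(C)C)c1)Oc1cc(O[Si](C)(C)C(C)(C)C)c(/C=C/[C@@H](C)CCC=C(C)C)c(O[Si](C)(C)C(C)(C)C)c1 | intermediate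
14 | lithium ynolate derived from 13 | [Li]OC#C[C@@H](c1ccc(O[Si](C)(C)C(C)(C)C)c(O[Si](C)(C)C(C)(C)C)c1)Oc1cc(O[Si](C)(C)C(C)(C)C)c(/C=C/[C@@H](C)CCC=C(C)C)c(O[Si](C)(C)C(C)(C)C)c1 | intermediate
15 | triisopropylsilyl ynol ether (name as in step 7) | CC(C)[Si](OC#C[C@@H](c1ccc(O[Si](C)(C)C(C)(C)C)c(O[Si](C)(C)C(C)(C)C)c1)Oc1cc(O[Si](C)(C)C(C)(C)C)c(/C=C/[C@@H](C)CCC=C(C)C)c(O[Si](C)(C)C(C)(C)C)c1)(C(C)C)C(C)C | intermediate
16 | (2S)-4-(triisopropylsilyloxy)-2H-chromene (name as in step 8) | CC(C)[Si](OC1=C[C@@H](c2ccc(O[Si](C)(C)C(C)(C)C)c(O[Si](C)(C)C(C)(C)C)c2)Oc2cc(O[Si](C)(C)C(C)(C)C)c(/C=C/[C@@H](C)CCC=C(C)C)c(O[Si](C)(C)C(C)(C)C)c21)(C(C)C)C(C)C | intermediate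
17 | (2S)-2-(3,4-dihydroxyphenyl)-6-[(1E,3S)-3,7-dimethylocta-1,6-dien-1-yl]-5,7-dihydroxychroman-4-one | CC(C)=CCC[C@H](C)/C=C/c1c(O)cc2c(c1O)C(=O)C[C@@H](c1ccc(O)c(O)c1)O2 | target

**Step count and risks**

Total steps: 9. Longest linear sequence: 7 steps (1, 2, 3, 6, 7, 8, 9, from 2-iodoresorcinol).

Step 7 (siloxyalkyne formation). The lithium ynolate may expel the C2 aryloxide by β-elimination, or the lithium bases may remove the propargylic C2–H, with loss of material or of configuration before O-silylation. The fallback sets out from 12 and comes back to the route at 17; it activates the alkyne terminus as an ynamide without any anionic intermediate. Copper-catalysed aerobic oxidative coupling of 12 with oxazolidin-2-one (CuCl2, pyridine, Na2CO3, O2, toluene, 70 °C) would give the ynamide F1. Catalytic HNTf2 (CH2Cl2, −78 to −20 °C) would form the keteniminium ion, which closes ring C in the same 6-endo manner to the enamide F2. Aqueous HF in MeCN would then hydrolyse the enamide to the C4 ketone and remove the four silyl ethers to give 17.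

Step 8 (ring closure). Three processes threaten it: heterolysis of the O1–C2 bond in the cationic intermediate (charge-accelerated [3,3] shift or opening to a chalcone-type cation), which would erode the configuration at C2; protonation of the side-chain alkenes followed by cation–olefin cyclisation; and slow closure because of peri strain between the silyloxy groups at C4 and C5. The fallback sets out from 12 and comes back at 17; it is a classical Friedel–Crafts cycloacylation. Dicyclohexylborane (THF, 0 °C) would add to the terminal alkyne of 12 to give the (E)-alkenylborane F3, and buffered oxidation (NaBO3·4H2O) would give the aldehyde F4. Pinnick oxidation (NaClO2, NaH2PO4, 2-methylbut-2-ene, t-BuOH/H2O) would give the acid F5. (CF3CO)2O in CH2Cl2 at 0 °C would close ring C through the mixed anhydride onto either of the two equivalent ortho carbons to give the tetrakis-silyl flavanone F6, which is desilylated under the conditions of step 9 to 17.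

Step 6 (propargylic etherification). C-propargylation at an ortho carbon of the electron-rich phenol may compete with O-attack, or facial control at the copper allenylidene may be insufficient. The fallback sets out from 8 and 6 and comes back at 12; it is stereospecific instead of enantioconvergent. Titanium/BINOL-mediated enantioselective addition of the zinc acetylide of trimethylsilylacetylene to 8 (Ti(O-i-Pr)4, the appropriate BINOL enantiomer, Et2Zn, toluene) would give the silylated carbinol F7. K2CO3 (cat.) in MeOH at 0 °C would remove the alkynyl silyl group to give the (R)-alkynol F8. A Mitsunobu reaction of F8 with 6 (PPh3, DIAD, toluene, 0 °C) would give 12 with inversion at C2.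

**Further compounds**

F1 | step 7 | 3-[(3R)-3-[3,4-bis(tert-butyldimethylsilyloxy)phenyl]-3-{3,5-bis(tert-butyldimethylsilyloxy)-4-[(1E,3S)-3,7-dimethylocta-1,6-dien-1-yl]phenoxy}prop-1-yn-1-yl]oxazolidin-2-one | O=C1OCCN1C#C[C@@H](c1ccc(O[Si](C)(C)C(C)(C)C)c(O[Si](C)(C)C(C)(C)C)c1)Oc1cc(O[Si](C)(C)C(C)(C)C)c(/C=C/[C@@H](C)CCC=C(C)C)c(O[Si](C)(C)C(C)(C)C)c1
F2 | step 7 | 3-{(2S)-2-[3,4-bis(tert-butyldimethylsilyloxy)phenyl]-5,7-bis(tert-butyldimethylsilyloxy)-6-[(1E,3S)-3,7-dimethylocta-1,6-dien-1-yl]-2H-chromen-4-yl}oxazolidin-2-one | O=C1OCCN1C1=C[C@@H](c2ccc(O[Si](C)(C)C(C)(C)C)c(O[Si](C)(C)C(C)(C)C)c2)Oc2cc(O[Si](C)(C)C(C)(C)C)c(/C=C/[C@@H](C)CCC=C(C)C)c(O[Si](C)(C)C(C)(C)C)c21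
F3 | step 8 | dicyclohexyl{(1E,3S)-3-[3,4-bis(tert-butyldimethylsilyloxy)phenyl]-3-{3,5-bis(tert-butyldimethylsilyloxy)-4-[(1E,3S)-3,7-dimethylocta-1,6-dien-1-yl]phenoxy}prop-1-en-1-yl}borane | B(/C=C/[C@@H](c1ccc(O[Si](C)(C)C(C)(C)C)c(O[Si](C)(C)C(C)(C)C)c1)Oc1cc(O[Si](C)(C)C(C)(C)C)c(/C=C/[C@@H](C)CCC=C(C)C)c(O[Si](C)(C)C(C)(C)C)c1)(C1CCCCC1)C1CCCCC1
F4 | step 8 | (3S)-3-[3,4-bis(tert-butyldimethylsilyloxy)phenyl]-3-{3,5-bis(tert-butyldimethylsilyloxy)-4-[(1E,3S)-3,7-dimethylocta-1,6-dien-1-yl]phenoxy}propanal | O=CC[C@@H](c1ccc(O[Si](C)(C)C(C)(C)C)c(O[Si](C)(C)C(C)(C)C)c1)Oc1cc(O[Si](C)(C)C(C)(C)C)c(/C=C/[C@@H](C)CCC=C(C)C)c(O[Si](C)(C)C(C)(C)C)c1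
F5 | step 8 | (3S)-3-[3,4-bis(tert-butyldimethylsilyloxy)phenyl]-3-{3,5-bis(tert-butyldimethylsilyloxy)-4-[(1E,3S)-3,7-dimethylocta-1,6-dien-1-yl]phenoxy}propanoic acid | OC(=O)C[C@@H](c1ccc(O[Si](C)(C)C(C)(C)C)c(O[Si](C)(C)C(C)(C)C)c1)Oc1cc(O[Si](C)(C)C(C)(C)C)c(/C=C/[C@@H](C)CCC=C(C)C)c(O[Si](C)(C)C(C)(C)C)c1
F6 | step 8 | (2S)-2-[3,4-bis(tert-butyldimethylsilyloxy)phenyl]-5,7-bis(tert-butyldimethylsilyloxy)-6-[(1E,3S)-3,7-dimethylocta-1,6-dien-1-yl]chroman-4-one | CC(C)=CCC[C@H](C)/C=C/c1c(O[Si](C)(C)C(C)(C)C)cc2c(c1O[Si](C)(C)C(C)(C)C)C(=O)C[C@@H](c1ccc(O[Si](C)(C)C(C)(C)C)c(O[Si](C)(C)C(C)(C)C)c1)O2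
F7 | step 6 | (1S)-1-[3,4-bis(tert-butyldimethylsilyloxy)phenyl]-3-(trimethylsilyl)prop-2-yn-1-ol | C[Si](C)(C)C#C[C@H](c1ccc(O[Si](C)(C)C(C)(C)C)c(O[Si](C)(C)C(C)(C)C)c1)O
F8 | step 6 | (1R)-1-[3,4-bis(tert-butyldimethylsilyloxy)phenyl]prop-2-yn-1-ol | C#C[C@H](c1ccc(O[Si](C)(C)C(C)(C)C)c(O[Si](C)(C)C(C)(C)C)c1)O
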